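**Plan** (isochroman-1-one numbering: C1 carbonyl, O2, C3, C4; ring A = benzene ring, ring B = lactone ring)
- Cuts, in retrosynthetic order: the O–CH3 bond of a phenol methyl ether; C3–C4 of ring B (ring closure); O2–C3 (addition of an acyl chloride across an aldehyde C=O); the C5'–C6' bond of the side chain (alkyl–alkenyl coupling).
- Forward: the side chain is joined first (dec-1-yne plus ethyl 6-bromohexanoate, then reduction to (E)-hexadec-7-enal). Ring A is bought as 2-methoxy-6-methylbenzoic acid and activated on both ortho arms (COCl, CH2Br). The halves are joined through the ester O2–C3, and ring B closes last but one at C3–C4.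
- Enabling feature: C3 carries the ring oxygen O2 and is the direct neighbour of benzylic C4 on ring A. With the C1–O2 ester in place, C3 can be a 1-chloroalkyl ester carbon (source of a stabilised α-acyloxy radical) and C4 a benzylic bromide. These two electrophilic carbons are united reductively at nickel.
- Stereochemistry: the (E)-alkene comes from syn-hydrozirconation of the terminal alkyne. C3 (R) comes from the chiral bis(oxazoline) ligand on nickel in the stereoconvergent ring closure.
- Helpers: Cl on C3 and Br on C4 are lost in the ring closure; the methyl ether on O8 is removed in the last step.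

Key step: step 6

Assumption: the sense of induction of the nickel/bis(oxazoline) catalyst in this ring-closing mode cannot be derived beforehand; the (S,S)-ligand is written, and its mirror image is to be used should a first run show the opposite sense at C3.

**Step 1**
Reactants: 1 dec-1-yne; 2 ethyl 6-bromohexanoate
Product: 4 ethyl (E)-hexadec-7-enoate, via (E)-dec-1-enylzirconocene chloride 3 (not isolated)
Conditions: Cp2Zr(H)Cl (1.25 equiv), THF, rt; then 2, Pd(acac)2 (2.5 mol %), LiBr (2 equiv), THF/NMP, 55 °C
Reagents that add atoms: none
Why: Syn-hydrozirconation of the terminal alkyne puts zirconium on C1 and fixes the (E)-geometry, and the alkenylzirconocene then enters the known Pd(acac)2/LiBr Negishi-type coupling with a primary alkyl bromide, which tolerates esters and β-hydrogens.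

**Step 2**
Reactants: 4 ethyl (E)-hexadec-7-enoate
Product: 6 (E)-hexadec-7-enal, via diisobutylaluminium hemiacetal 5 (not isolated)
Conditions: i-Bu2AlH (1.05 equiv), CH2Cl2, –78 °C; MeOH, then aq. potassium sodium tartrate
Reagents that add atoms: none
Why: Partial reduction of an ester with DIBAL-H, in which the tetrahedral aluminium hemiacetal is stable at –78 °C and releases the aldehyde only on work-up, while the isolated alkene is inert.

**Step 3**
Reactants: 7 2-methoxy-6-methylbenzoic acid
Product: 8 2-methoxy-6-methylbenzoyl chloride
Conditions: (COCl)2 (1.2 equiv), DMF (cat.), CH2Cl2, 0 °C → rt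
Reagents that add atoms: oxalyl chloride, ClC(=O)C(=O)Cl
Why: Standard DMF-catalysed conversion of a carboxylic acid into its acid chloride, to which the methyl ether and the ortho-methyl group are indifferent.

**Step 4**
Reactants: 8 2-methoxy-6-methylbenzoyl chloride
Product: 9 2-(bromomethyl)-6-methoxybenzoyl chloride
Conditions: NBS (1.05 equiv), AIBN (5 mol %), PhCF3, 85 °C
Reagents that add atoms: N-bromosuccinimide, O=C1CCC(=O)N1Br
Why: Wohl–Ziegler benzylic bromination, known for toluoyl chlorides and for the corresponding methyl ester; the acyl group deactivates ring A towards ionic ring bromination.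

**Step 5**
Reactants: 9 2-(bromomethyl)-6-methoxybenzoyl chloride; 6 (E)-hexadec-7-enal
Product: 10 (E)-1-chlorohexadec-7-en-1-yl 2-(bromomethyl)-6-methoxybenzoate (racemic at the chlorine-bearing carbon)
Conditions: ZnCl2 (5 mol %), CH2Cl2, –10 °C → rt, anhydrous; short silica plug, used at once
Reagents that add atoms: none
Why: Lewis-acid-catalysed addition of an acyl chloride across the aldehyde C=O (1-chloroalkyl ester formation), in which every atom of 6 and 9 ends up in 10; the new C–Cl centre is left racemic on purpose because step 6 is stereoconvergent.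

**Step 6**
Reactants: 10 (E)-1-chlorohexadec-7-en-1-yl 2-(bromomethyl)-6-methoxybenzoate
Product: 11 (R)-8-methoxy-3-[(E)-pentadec-6-en-1-yl]isochroman-1-one
Conditions: NiBr2(MeOCH2CH2OMe) (10 mol %), (S,S)-Ph-BOX = 2,2'-(propane-2,2-diyl)bis[(4S)-4-phenyl-4,5-dihydrooxazole] (12 mol %), Mn powder (3 equiv), NaI (20 mol %), Me3SiCl (10 mol %), DMA/THF 1:1, 0 °C → rt; 10 added over 8 h to 0.01 M
Reagents that add atoms: none
Why: Proposed new method: zerovalent nickel, kept low-valent by Mn, adds oxidatively to the benzylic C–Br bond (C4) of 10, and a monovalent nickel species abstracts chlorine from the 1-chloroalkyl ester carbon to give a planar α-acyloxyalkyl radical at C3, which is captured at the benzylnickel centre to a seven-membered trivalent nickelacycle that reductively eliminates the C3–C4 bond. The closest known reaction types are the nickel/bis(oxazoline)-catalysed enantioconvergent alkyl–alkyl coupling of racemic 1-haloalkyl esters with alkylzinc reagents (giving esters of dialkyl carbinols) and the nickel-catalysed asymmetric reductive cross-coupling of benzylic chlorides; without precedent is the ring-closing union of these two electrophilic carbons inside one molecule. Ring B closes as a six-membered lactone by C(sp3)–C(sp3) reductive elimination, formally a 6-exo-tet closure of the C3 radical onto nickel-bound C4. C3 is the only new stereocentre and is set by the chiral bis(oxazoline) ligand on nickel during radical capture and reductive elimination, so both enantiomers of 10 should converge on (R)-11. The step needs cyclisation to win over intermolecular benzyl–benzyl coupling, over β-hydride elimination to an enol ester and over a ligand-free racemic closure at the Mn surface; the rigid ortho-disubstituted benzoate holds C3 and C4 in a 1,6-relationship, slow addition at high dilution favours the intramolecular path, and no nickel hydride is formed, so the (E)-alkene should stay untouched.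

**Step 7**
Reactants: 11 (R)-8-methoxy-3-[(E)-pentadec-6-en-1-yl]isochroman-1-one
Product: 13 (R)-8-hydroxy-3-[(E)-pentadec-6-en-1-yl]isochroman-1-one, via aryloxydichloroborane chelate 12 (not isolated)
Conditions: BCl3 (2.5 equiv), CH2Cl2, –78 → 0 °C; then H2O
Reagents that add atoms: none
Why: Chelation-directed Lewis-acid demethylation, in which boron bound to the lactone carbonyl cleaves only the peri O–CH3 bond at low temperature, leaving the lactone, the C3 stereocentre and the isolated (E)-alkene alone.

**Compound list**
1 | dec-1-yne | CCCCCCCCC#C | starting material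
2 | ethyl 6-bromohexanoate | CCOC(=O)CCCCCBr | starting material
3 | (E)-dec-1-enylzirconocene chloride | CCCCCCCC/C=C/[Zr](Cl)(C1C=CC=C1)C1C=CC=C1 | intermediate
4 | ethyl (E)-hexadec-7-enoate | CCCCCCCC/C=C/CCCCCC(=O)OCC | intermediate
5 | diisobutylaluminium hemiacetal of 4 | CCCCCCCC/C=C/CCCCCC(OCC)O[Al](CC(C)C)CC(C)C | intermediate
6 | (E)-hexadec-7-enal | CCCCCCCC/C=C/CCCCCC=O | intermediate
7 | 2-methoxy-6-methylbenzoic acid | COc1cccc(C)c1C(=O)O | starting material
8 | 2-methoxy-6-methylbenzoyl chloride | COc1cccc(C)c1C(=O)Cl | intermediate
9 | 2-(bromomethyl)-6-methoxybenzoyl chloride | COc1cccc(CBr)c1C(=O)Cl | intermediate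
10 | (E)-1-chlorohexadec-7-en-1-yl 2-(bromomethyl)-6-methoxybenzoate (racemic) | CCCCCCCC/C=C/CCCCCC(Cl)OC(=O)c1c(CBr)cccc1OC | intermediate
11 | (R)-8-methoxy-3-[(E)-pentadec-6-en-1-yl]isochroman-1-one | CCCCCCCC/C=C/CCCCC[C@@H]1Cc2cccc(OC)c2C(=O)O1 | intermediate
12 | (R)-8-(dichloroboryloxy)-3-[(E)-pentadec-6-en-1-yl]isochroman-1-one | CCCCCCCC/C=C/CCCCC[C@@H]1Cc2cccc(OB(Cl)Cl)c2C(=O)O1 | intermediate
13 | (R)-8-hydroxy-3-[(E)-pentadec-6-en-1-yl]isochroman-1-one | CCCCCCCC/C=C/CCCCC[C@@H]1Cc2cccc(O)c2C(=O)O1 | target

**Step count:** 7 steps in total. Longest linear sequence: 5 steps (steps 1, 2, 5, 6, 7 from 1 and 2; equally steps 3, 4, 5, 6, 7 from 7).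

**Steps most likely to fail**

Step 6. Ring closure may lose to intermolecular benzyl–benzyl coupling or to simple reduction of one C–halogen bond. Enantioselection may also be eroded by a ligand-free closure through a benzylmanganese species. The fallback uses known chemistry, sets out from 6 and comes back at 11. Corey–Chaykovsky epoxidation of 6 (trimethylsulfonium iodide, NaH, DMSO/THF) should give racemic 2-[(E)-pentadec-6-en-1-yl]oxirane F1. Hydrolytic kinetic resolution with the (salen)Co(OAc) complex of trivalent cobalt (the antipode that hydrolyses the (S)-epoxide, 0.55 equiv H2O) should leave (R)-2-[(E)-pentadec-6-en-1-yl]oxirane F2. Directed ortho-lithiation of commercial N,N-diethyl-2-methoxybenzamide (s-BuLi, TMEDA, THF, –78 °C) gives N,N-diethyl-2-lithio-6-methoxybenzamide F3. F3 opens F2 at its terminal carbon in the presence of BF3·OEt2 to give N,N-diethyl-2-[(2R,8E)-2-hydroxyheptadec-8-en-1-yl]-6-methoxybenzamide F4. TsOH in refluxing toluene should lactonise F4 to 11 with loss of diethylamine. The C3 configuration then comes from the resolved epoxide, and ring B closes by C–O bond formation.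

Step 5. The doubly ortho-substituted acyl chloride may add sluggishly to the aldehyde. Halide exchange at the benzylic carbon, Lewis-acid-induced collapse to a phthalide and hydrolysis of the 1-chloroalkyl ester on handling may also intervene. The fallback sets out from 8 and 6 and comes back at 11. Ethanol/pyridine converts 8 into ethyl 2-methoxy-6-methylbenzoate F5. LDA (THF, –78 °C) gives the laterally lithiated ethyl 2-(lithiomethyl)-6-methoxybenzoate F6. Its addition to 6, with lactonisation of the resulting alkoxide in the flask, should give racemic 8-methoxy-3-[(E)-pentadec-6-en-1-yl]isochroman-1-one F7. Preparative HPLC on a chiral stationary phase then delivers 11.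

Step 4. Ionic bromination of ring A, over-bromination at the benzylic carbon and loss of the acyl chloride function (N-acylation of succinimide, hydrolysis) may compete. The fallback sets out from 7 and comes back at 11. Methylation (MeI, K2CO3, DMF) gives methyl 2-methoxy-6-methylbenzoate F8. Wohl–Ziegler bromination of this robust ester (NBS, AIBN, PhCF3, reflux) gives methyl 2-(bromomethyl)-6-methoxybenzoate F9. Heating neat at about 150 °C closes 7-methoxyisobenzofuran-1(3H)-one F10 with loss of bromomethane. Ring-opening chlorination (SOCl2, BF3·OEt2 cat., BnEt3NCl cat., 110 °C) installs both halides at once in 2-(chloromethyl)-6-methoxybenzoyl chloride F11. Addition of F11 to 6 as in step 5 gives (E)-1-chlorohexadec-7-en-1-yl 2-(chloromethyl)-6-methoxybenzoate F12. Under the conditions of step 6, with the benzylic chloride activated by NaI, F12 should close to 11.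

**Further compounds**
F1 | step 6 | racemic 2-[(E)-pentadec-6-en-1-yl]oxirane | CCCCCCCC/C=C/CCCCCC1CO1
F2 | step 6 | (R)-2-[(E)-pentadec-6-en-1-yl]oxirane | CCCCCCCC/C=C/CCCCC[C@@H]1CO1
F3 | step 6 | N,N-diethyl-2-lithio-6-methoxybenzamide | CCN(CC)C(=O)c1c([Li])cccc1OC
F4 | step 6 | N,N-diethyl-2-[(2R,8E)-2-hydroxyheptadec-8-en-1-yl]-6-methoxybenzamide | CCCCCCCC/C=C/CCCCC[C@@H](O)Cc1cccc(OC)c1C(=O)N(CC)CC
F5 | step 5 | ethyl 2-methoxy-6-methylbenzoate | CCOC(=O)c1c(C)cccc1OC
F6 | step 5 | ethyl 2-(lithiomethyl)-6-methoxybenzoate | CCOC(=O)c1c(C[Li])cccc1OC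
F7 | step 5 | racemic 8-methoxy-3-[(E)-pentadec-6-en-1-yl]isochroman-1-one | CCCCCCCC/C=C/CCCCCC1Cc2cccc(OC)c2C(=O)O1
F8 | step 4 | methyl 2-methoxy-6-methylbenzoate | COC(=O)c1c(C)cccc1OC
F9 | step 4 | methyl 2-(bromomethyl)-6-methoxybenzoate | COC(=O)c1c(CBr)cccc1OC
F10 | step 4 | 7-methoxyisobenzofuran-1(3H)-one | COc1cccc2COC(=O)c12
F11 | step 4 | 2-(chloromethyl)-6-methoxybenzoyl chloride | COc1cccc(CCl)c1C(=O)Cl
F12 | step 4 | (E)-1-chlorohexadec-7-en-1-yl 2-(chloromethyl)-6-methoxybenzoate | CCCCCCCC/C=C/CCCCCC(Cl)OC(=O)c1c(CCl)cccc1OC
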